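**Retrosynthetic overview**
Ring A is the cyclohexenone (C1 carbonyl, C2=C3, quaternary C4, C5, C6). Ring B is the furan-2(5H)-one. The chain C1'–C10' joins C4 to ring B.
C3–C4 (ring A) and C1'–C2' (chain) are cut together: a domino 6-exo carbopalladation/allyl Suzuki–Miyaura coupling of the C10 iodoenone 15 with the C15 allylboronate 7.
Enabling feature: C4 bears C3 (sp2), C5, CH3 and C1'H2, so C1' is a neopentyl carbon without β-hydrogen, and C2' is allylic to C3'=C4'. An isopropenyl group on C5 is therefore a latent C4(CH3)(C1'H2–).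
15 comes from a crotonyl imide (auxiliary-controlled conjugate addition sets C5, then Weinreb amide, ynone, hydroiodination). 7 comes from (E)-geranylacetone (α'-hydroxylation, ylide butenolide closure, Riley oxidation, allylic borylation).
Ring order: ring B closes in step 2, ring A closes last in step 10.
Key step: step 10

Assumption: commercial geranylacetone is used as the single 5E isomer, and the palladium species 16 and 17 are drawn without their phosphine ligand.

Step 1
Reactants: 1 (5E)-6,10-dimethylundeca-5,9-dien-2-one ((E)-geranylacetone)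
Product: 3 (5E)-1-hydroxy-6,10-dimethylundeca-5,9-dien-2-one, via lithium enolate 2 (not isolated)
Conditions: LDA, THF, −78 °C; 2-(phenylsulfonyl)-3-phenyloxaziridine, −78 °C; aq NH4Cl
Reagents that add atoms: 2-(phenylsulfonyl)-3-phenyloxaziridine, O=S(=O)(N1OC1c1ccccc1)c1ccccc1
Why: Kinetic deprotonation at the CH3 side followed by oxygen transfer from the N-sulfonyloxaziridine (enolate hydroxylation) should give the primary α-hydroxy ketone and leave both trisubstituted alkenes alone; no stereocentre is formed.

Step 2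
Reactants: 3 (5E)-1-hydroxy-6,10-dimethylundeca-5,9-dien-2-one
Product: 5 4-[(3E)-4,8-dimethylnona-3,7-dien-1-yl]furan-2(5H)-one, via acyl ylide 4 (not isolated)
Conditions: Ph3P=C=C=O, toluene, reflux
Reagents that add atoms: (triphenylphosphoranylidene)ketene, O=C=C=P(c1ccccc1)(c1ccccc1)c1ccccc1
Why: The alcohol adds to the cumulated ylide, and the resulting ester ylide closes ring B by an intramolecular Wittig reaction on the neighbouring ketone; no stereocentre is formed.

Step 3
Reactants: 5 4-[(3E)-4,8-dimethylnona-3,7-dien-1-yl]furan-2(5H)-one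
Product: 6 4-[(3E,7E)-9-hydroxy-4,8-dimethylnona-3,7-dien-1-yl]furan-2(5H)-one
Conditions: SeO2 (cat.), t-BuOOH, salicylic acid (cat.), CH2Cl2, 0 °C to rt, stopped at partial conversion
Reagents that add atoms: tert-butyl hydroperoxide, CC(C)(C)OO
Why: The Riley allylic oxidation (ene reaction, then [2,3]-shift) should attack the terminal gem-dimethyl alkene at its E methyl group and give the E allylic alcohol; the electron-poor butenolide alkene should not react.

Step 4
Reactants: 6 4-[(3E,7E)-9-hydroxy-4,8-dimethylnona-3,7-dien-1-yl]furan-2(5H)-one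
Product: 7 4-[(3E,7E)-4,8-dimethyl-9-(4,4,5,5-tetramethyl-1,3,2-dioxaborolan-2-yl)nona-3,7-dien-1-yl]furan-2(5H)-one
Conditions: B2pin2, Pd(MeCN)4(BF4)2 (5 mol %), DMSO/MeOH 1:1, 40 °C
Reagents that add atoms: bis(pinacolato)diboron, CC1(C)OB(OC1(C)C)B1OC(C)(C)C(C)(C)O1
Why: Palladium-catalysed allylic C–OH borylation via a syn π-allyl complex should place boron on the primary terminus with the E alkene retained, under conditions mild enough for the lactone.

Step 5
Reactants: 8 4-benzyl-1,3-oxazolidin-2-one (enantiomer chosen for the 3R configuration of 12), 9 (2E)-but-2-enoyl chloride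
Product: 11 4-benzyl-3-[(2E)-but-2-enoyl]-1,3-oxazolidin-2-one, via lithium oxazolidinonide 10 (not isolated)
Conditions: n-BuLi, THF, −78 °C; then 9, −78 to 0 °C
Reagents that add atoms: none
Why: N-Acylation of the lithiated auxiliary is a standard imide synthesis and leaves the auxiliary stereocentre and the E alkene unchanged.

Step 6
Reactants: 11 4-benzyl-3-[(2E)-but-2-enoyl]-1,3-oxazolidin-2-one
Product: 12 4-benzyl-3-[(3R)-3,4-dimethylpent-4-enoyl]-1,3-oxazolidin-2-one
Conditions: isopropenylMgBr, CuBr·SMe2 (1:1), THF/Me2S, −78 to −20 °C; aq NH4Cl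
Reagents that add atoms: isopropenylmagnesium bromide, C=C(C)[Mg]Br
Why: In this auxiliary-controlled organocopper conjugate addition the magnesium-chelated syn, s-cis imide is attacked on the face opposite the benzyl group, so the appropriate auxiliary enantiomer should set the future C5 as R.

Step 7
Reactants: 12 4-benzyl-3-[(3R)-3,4-dimethylpent-4-enoyl]-1,3-oxazolidin-2-one
Product: 13 (3R)-N-methoxy-N,3,4-trimethylpent-4-enamide
Conditions: MeNH(OMe)·HCl, AlMe3, CH2Cl2, −10 °C to rt; 0.5 M HCl
Reagents that add atoms: N,O-dimethylhydroxylamine hydrochloride, CNOC.Cl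
Why: Aluminium-amide aminolysis of the exocyclic imide carbonyl gives the Weinreb amide and frees the auxiliary; the β-stereocentre is not enolisable and should be kept.

Step 8
Reactants: 13 (3R)-N-methoxy-N,3,4-trimethylpent-4-enamide
Product: 14 (6R)-6,7-dimethyloct-7-en-2-yn-4-one
Conditions: 1-propynylMgBr, THF, 0 °C; aq NH4Cl
Reagents that add atoms: 1-propynylmagnesium bromide, CC#C[Mg]Br
Why: In the Weinreb ketone synthesis the chelated tetrahedral adduct survives until work-up, so over-addition and conjugate addition to the ynone should be avoided.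

Step 9
Reactants: 14 (6R)-6,7-dimethyloct-7-en-2-yn-4-one
Product: 15 (2Z,6R)-2-iodo-6,7-dimethylocta-2,7-dien-4-one
Conditions: NaI, AcOH, rt, dark
Reagents that add atoms: sodium iodide, [Na+].[I-]
Why: Conjugate hydroiodination of the ynone (iodide attack at the β-carbon, then anti protonation of the allenol) should give the Z β-iodoenone with iodine cis to the acyl chain; the unactivated isopropenyl group should not react.

Step 10
Reactants: 15 (2Z,6R)-2-iodo-6,7-dimethylocta-2,7-dien-4-one, 7 4-[(3E,7E)-4,8-dimethyl-9-(4,4,5,5-tetramethyl-1,3,2-dioxaborolan-2-yl)nona-3,7-dien-1-yl]furan-2(5H)-one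
Product: 18 cyclolinteinone, via vinylpalladium iodide 16 (not isolated), via neopentylpalladium iodide 17 (not isolated)
Conditions: Pd2(dba)3 (2.5 mol %), dppf (6 mol %), CsF (3 equiv), THF, 65 °C, 7 added over 6 h
Reagents that add atoms: none
Why: Proposed new method: oxidative addition of Pd(0) into the C3–I bond gives 16, syn-carbopalladation of the isopropenyl group forms C3–C4 and the σ-alkylpalladium 17, and fluoride-assisted transmetalation with 7 followed by alkyl–allyl reductive elimination forms C1'–C2' and releases 18. The closest known reaction types are the Pd(0)-catalysed 6-exo cyclisation of (Z)-1-iodo-1,6-dienes onto 1,1-disubstituted alkenes, the cyclisation/anion-capture variant of the Mizoroki–Heck reaction and the Suzuki–Miyaura coupling of allylboronates; what is new is the capture of a neopentyl-type alkylpalladium by an allylboronate. Ring A closes in the 6-exo-trig mode, which the Z geometry of the iodoenone (Pd cis to the acyl chain) and the 1,1-disubstitution of the alkene enforce. The new quaternary centre C4 is controlled by C5: in the half-chair insertion state the C5 methyl is pseudo-equatorial, the C4=CH2 bond must lie parallel to the C3–Pd bond and so becomes the pseudo-axial C1', and the C4 methyl stays pseudo-equatorial as the smaller group next to the C3 methyl, which should give the trans-4,5-dimethyl (4R,5R) array. Cyclisation must outrun direct vinyl–allyl coupling, and coupling must occur at the primary allyl terminus with the E alkene kept; the first is served by the intramolecular insertion plus slow addition of 7, the second by the bulk of the neopentyl partner acting on the syn π-allyl. Because 17 has no β-hydrogen, it should persist long enough to be intercepted.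

**Compound list**
1 | (5E)-6,10-dimethylundeca-5,9-dien-2-one | CC(C)=CCC/C(C)=C/CCC(C)=O | starting material
2 | lithium (5E)-6,10-dimethylundeca-1,5,9-trien-2-olate | CC(C)=CCC/C(C)=C/CCC(=C)O[Li] | intermediate
3 | (5E)-1-hydroxy-6,10-dimethylundeca-5,9-dien-2-one | CC(C)=CCC/C(C)=C/CCC(=O)CO | intermediate
4 | (5E)-6,10-dimethyl-2-oxoundeca-5,9-dien-1-yl (triphenylphosphoranylidene)acetate | CC(C)=CCC/C(C)=C/CCC(=O)COC(=O)C=P(c1ccccc1)(c1ccccc1)c1ccccc1 | intermediate
5 | 4-[(3E)-4,8-dimethylnona-3,7-dien-1-yl]furan-2(5H)-one | CC(C)=CCC/C(C)=C/CCC1=CC(=O)OC1 | intermediate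
6 | 4-[(3E,7E)-9-hydroxy-4,8-dimethylnona-3,7-dien-1-yl]furan-2(5H)-one | OC/C(C)=C/CC/C(C)=C/CCC1=CC(=O)OC1 | intermediate
7 | 4-[(3E,7E)-4,8-dimethyl-9-(4,4,5,5-tetramethyl-1,3,2-dioxaborolan-2-yl)nona-3,7-dien-1-yl]furan-2(5H)-one | CC1(C)OB(C/C(C)=C/CC/C(C)=C/CCC2=CC(=O)OC2)OC1(C)C | intermediate
8 | 4-benzyl-1,3-oxazolidin-2-one (one enantiomer; auxiliary stereocentre left unspecified in the SMILES of 8 and 10–12) | O=C1NC(Cc2ccccc2)CO1 | starting material
9 | (2E)-but-2-enoyl chloride | C/C=C/C(=O)Cl | starting material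
10 | lithium salt of 4-benzyl-1,3-oxazolidin-2-one | [Li]N1C(Cc2ccccc2)COC1=O | intermediate
11 | 4-benzyl-3-[(2E)-but-2-enoyl]-1,3-oxazolidin-2-one | C/C=C/C(=O)N1C(Cc2ccccc2)COC1=O | intermediate
12 | 4-benzyl-3-[(3R)-3,4-dimethylpent-4-enoyl]-1,3-oxazolidin-2-one | O=C(C[C@@H](C)C(C)=C)N1C(Cc2ccccc2)COC1=O | intermediate
13 | (3R)-N-methoxy-N,3,4-trimethylpent-4-enamide | CON(C)C(=O)C[C@@H](C)C(C)=C | intermediate
14 | (6R)-6,7-dimethyloct-7-en-2-yn-4-one | CC#CC(=O)C[C@@H](C)C(C)=C | intermediate
15 | (2Z,6R)-2-iodo-6,7-dimethylocta-2,7-dien-4-one | C/C(I)=C/C(=O)C[C@@H](C)C(C)=C | intermediate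
16 | [(2Z,6R)-6,7-dimethyl-4-oxoocta-2,7-dien-2-yl]palladium(II) iodide | C/C([Pd]I)=C/C(=O)C[C@@H](C)C(C)=C | intermediate
17 | {[(1R,6R)-1,2,6-trimethyl-4-oxocyclohex-2-en-1-yl]methyl}palladium(II) iodide | CC1=CC(=O)C[C@@H](C)[C@@]1(C)C[Pd]I | intermediate
18 | cyclolinteinone, 4-[(3E,7E)-4,8-dimethyl-10-[(1R,6R)-1,2,6-trimethyl-4-oxocyclohex-2-en-1-yl]deca-3,7-dien-1-yl]furan-2(5H)-one | CC1=CC(=O)C[C@@H](C)[C@@]1(C)CC/C(C)=C/CC/C(C)=C/CCC1=CC(=O)OC1 | target

Total step count: 10. Longest linear sequence: 6 (steps 5–10).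

**Steps most likely to fail**

Step 10. Several things may go wrong:
- Transmetalation may overtake the 6-exo insertion, so that the vinyl and allyl groups couple directly.
- The allyl group may couple at its secondary terminus.
- The alkylpalladium may insert 3-exo into the enone.
- Facial selectivity at C4 may be poor.

The fallback separates the two events with known chemistry. It sets out from 15 and 6 and returns at 18. Pd(OAc)2/dppf in hot toluene isomerises 15 by iodine-atom-transfer cyclisation to the neopentyl iodide (4R,5R)-4-(iodomethyl)-3,4,5-trimethylcyclohex-2-en-1-one F1. Alcohol 6 is acetylated (Ac2O, pyridine) to the allylic acetate (2E,6E)-2,6-dimethyl-9-(5-oxo-2,5-dihydrofuran-3-yl)nona-2,6-dien-1-yl acetate F2. A nickel-catalysed reductive cross-electrophile allylation (NiCl2·glyme, 4,4'-di-tert-butyl-2,2'-bipyridine, Zn, DMA) then joins F1 and F2 at the primary allyl terminus to give 18.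

Step 3. Allylic oxidation may also occur at the internal alkene, and the alcohol may be over-oxidised, so material could be lost in separations. The fallback replaces C–H oxidation by alkene exchange. It sets out from 5 and returns at 6. Cross metathesis of the prenyl terminus with methacrolein (Hoveyda–Grubbs second-generation catalyst, CH2Cl2, 40 °C) should give the enal (2E,6E)-2,6-dimethyl-9-(5-oxo-2,5-dihydrofuran-3-yl)nona-2,6-dienal F3. A Luche reduction (NaBH4, CeCl3, MeOH, −78 °C) then converts F3 into 6.

Step 1. The enolate may add to the sulfonimine co-product, or it may equilibrate to the internal enolate and lose regiocontrol. The fallback avoids both the oxaziridine and the ketenylidene ylide. It sets out from 1 and returns at 5.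
- LDA/TMSCl gives the kinetic silyl enol ether trimethyl{[(5E)-6,10-dimethylundeca-1,5,9-trien-2-yl]oxy}silane F4.
- NBS at −78 °C gives the bromoketone (5E)-1-bromo-6,10-dimethylundeca-5,9-dien-2-one F5.
- Potassium diethylphosphonoacetate in DMF gives the ester (5E)-6,10-dimethyl-2-oxoundeca-5,9-dien-1-yl (diethoxyphosphoryl)acetate F6.
- An intramolecular Horner–Wadsworth–Emmons reaction (K2CO3, 18-crown-6, toluene) closes F6 to 5.

**Further compounds**
F1 | step 10 | (4R,5R)-4-(iodomethyl)-3,4,5-trimethylcyclohex-2-en-1-one | CC1=CC(=O)C[C@@H](C)[C@@]1(C)CI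
F2 | step 10 | (2E,6E)-2,6-dimethyl-9-(5-oxo-2,5-dihydrofuran-3-yl)nona-2,6-dien-1-yl acetate | CC(=O)OC/C(C)=C/CC/C(C)=C/CCC1=CC(=O)OC1
F3 | step 3 | (2E,6E)-2,6-dimethyl-9-(5-oxo-2,5-dihydrofuran-3-yl)nona-2,6-dienal | O=C/C(C)=C/CC/C(C)=C/CCC1=CC(=O)OC1
F4 | step 1 | trimethyl{[(5E)-6,10-dimethylundeca-1,5,9-trien-2-yl]oxy}silane | CC(C)=CCC/C(C)=C/CCC(=C)O[Si](C)(C)C
F5 | step 1 | (5E)-1-bromo-6,10-dimethylundeca-5,9-dien-2-one | CC(C)=CCC/C(C)=C/CCC(=O)CBr
F6 | step 1 | (5E)-6,10-dimethyl-2-oxoundeca-5,9-dien-1-yl (diethoxyphosphoryl)acetate | CC(C)=CCC/C(C)=C/CCC(=O)COC(=O)CP(=O)(OCC)OCC
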